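3 questions stand below, and I answer them with one bracket per flask: a ceiling, a floor, and a test of whether the brackets overlap.

| flask | starting material | partner | remark | time |
|---|---|---|---|---|
| delta | 1.8 M | 0.96 M | run made earlier |  |
| alpha | 1.8 M | 0.72 M | run made earlier |  |
| north | 1.2 M | 1.44 M |  | 4.0 h |
| east | 1.8 M | 1.44 M |  | 12 h |

| run | time / h | target / % | starting material / % |
|---|---|---|---|
| delta | 1.33 | 20.3 | 57.6 |
| delta | 2.50 | 16.1 | 46.0 |
| delta | 4.00 | 10.7 | 38.4 |
| delta | 5.00 | 7.3 | 35.2 |
| delta | 6.00 | 5.7 | 33.2 |
| delta | 8.00 | 3.3 | 30.3 |
| alpha | 1.33 | 15.8 | 67.0 |
| alpha | 2.50 | 11.7 | 56.2 |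
| alpha | 4.00 | 7.7 | 49.9 |
| alpha | 5.00 | 5.2 | 47.4 |
| alpha | 6.00 | 3.8 | 45.3 |
| alpha | 8.00 | 2.0 | 43.9 |

(each reading ± 0.3 percentage points)

- which of the two ends with the higher amount of target, in percent of the starting material charged ("neither" if they lie within 2 percentage points) (north / east / neither)
- target at the end, in percent of the starting material charged, north
- target at the end, in percent of the starting material charged, east

- the numbers in the tables scatter with a standard deviation of 0.3 percentage points

1. Ceiling. From alpha to delta, partner rises by a factor of 1.33. Target at the first reading rises by 1.28, which is less, but at the last reading it rises by 1.65, which is more, though less than the square of the partner factor, 1.78. So I scale the first delta reading by the partner ratio 1.50, scale the last by its square, and count no fading. North, reckoned in molar amount from the delta reading at 1.33 h, gets 45.7%. East, from the delta reading at 8.00 h, gets 7.43%.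

2. Fade rate. The fade rate is the fraction of target lost per hour late in a run, a pseudo-first-order constant. Alpha gives 0.319 h⁻¹ and delta gives 0.265 h⁻¹, which is slower. I use the faster reading, to keep the floor low.

3. Floor. Applying that fade to each ceiling up to the asked time gives 19.5% for north and 2.08% for east.

4. Commitment. The floor of north stands above the ceiling of east, so I say north ends higher.

5. The forecast says north, with 33% for north and 10% for east. Its ground for north is that “little starting material remains to destroy the target”. Its north lies inside my bracket, and its east lies above my ceiling.

    starting material + target → side product (k = 7.00 × 10⁻⁵ M⁻¹ s⁻¹)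
    target ⇌ isomer of the product (K = 29.0, k = 9.00 × 10⁻⁵ s⁻¹)
    starting material + partner ⇌ target + by-product (K = 6.60, k = 2.60 × 10⁻⁴ M⁻¹ s⁻¹)
    partner ⇌ dormant form (K = 0.500, k = 6.30 × 10⁻⁴ s⁻¹)

The flask gives north, with 22.5% in north and 3.73% in east. At the end of east, isomer of the product stands at 44.5% and side product at 42.2%, where each side product counts as two. The fade rate, applied to the 9.53% of east at 6.00 h, gives a floor of 1.41% at the end, and east stands above it. Applied to north left until 15 h, it gives a floor of 0.677%, and that flask holds 3.88%.

(The data were computed with constants of no real substance; the scatter is artificial.)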